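Everything rests on opening quinone ring B (C1, C2, C3, C4, C4a, C8a) into a phthaloyl unit, with acyl carbons C1 and C4 on C8a and C4a, and the bridge C2=C3. That bridge carries nothing but the C1' chain, so it maps onto a terminal alkyne. A cobalt-inserted benzocyclobutenedione takes up the finished (R)-propargylic ester in one operation, forming C1–C2 and C3–C4, closing ring B and importing the C1' stereocentre and both ester groups. The precursor is the isolable dimethylglyoxime–pyridine phthaloylcobalt chloride of 3,6-bis(methoxymethoxy)benzocyclobutenedione, freed from triphenylphosphine, plus (R)-6-methylhept-5-en-1-yn-3-yl 3-acetoxy-3-methylbutanoate. Chelation-assisted removal of the two peri methoxymethyl ethers finishes the synthesis.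

Key step: step 12

Remark on the chemistry: C1' of the target is (R). The alkynyl carbon of the propargylic ester and C2 of the quinone hold the same rank at C1', so the (R)-alkyne gives the (R)-quinone with unchanged descriptor.

Step 1
Reactants: 1 2-bromo-1,4-dimethoxybenzene; 2 1,1-diethoxyethene
Product: 5 3,6-dimethoxybenzocyclobutenone, via 3,6-dimethoxybenzyne 3 (not isolated), via diethyl ketal 4 (not isolated)
Conditions: NaNH2 (2.5 equiv), 2 (2 equiv), THF, reflux; then 1 M HCl, THF, rt
Reagents that add atoms: water, O
Why: NaNH2 removes the proton flanked by Br and OMe and bromide leaves, the symmetric aryne is trapped by the electron-rich ketene acetal in an aryne [2+2] cycloaddition with no regiochemical issue, and dilute acid hydrolyses the ketal to the ketone.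

Step 2
Reactants: 5 3,6-dimethoxybenzocyclobutenone
Product: 7 3,6-dimethoxybenzocyclobutene-1,2-dione, via geminal dibromo ketone 6 (not isolated)
Conditions: NBS (2.2 equiv), (PhCO2)2 (cat.), PhCF3, reflux; concentrate; then 50% aq. H2SO4, 60 °C
Reagents that add atoms: water, O
Why: Wohl–Ziegler radical bromination attacks the only benzylic CH2, which is also alpha to the ketone, and acid hydrolysis of the geminal dibromide unmasks the second carbonyl, while methyl ethers resist both hydrogen abstraction and hot sulfuric acid.

Step 3
Reactants: 7 3,6-dimethoxybenzocyclobutene-1,2-dione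
Product: 8 3,6-dihydroxybenzocyclobutene-1,2-dione
Conditions: BBr3 (3 equiv), CH2Cl2, −78 → 0 °C; then H2O
Reagents that add atoms: none
Why: BBr3 ether cleavage (Lewis-acid demethylation) is fast for aryl methyl ethers flanked by an acyl group, and the benzocyclobutenedione core, which is itself formed in hot sulfuric acid, tolerates acids far better than nucleophiles.

Step 4
Reactants: 8 3,6-dihydroxybenzocyclobutene-1,2-dione
Product: 9 3,6-bis(methoxymethoxy)benzocyclobutene-1,2-dione
Conditions: MOMCl (3 equiv), i-Pr2NEt (4 equiv), CH2Cl2, 0 °C → rt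
Reagents that add atoms: chloromethyl methyl ether, COCCl
Why: Williamson-type O-alkylation of the two acidic acyl-phenols under a hindered amine base that cannot add to the strained dione installs acetal ethers that should survive the cobalt chemistry and leave under mild Lewis acid at the end.

Step 5
Reactants: 10 4-methylpent-3-enoic acid
Product: 11 N-methoxy-N,4-dimethylpent-3-enamide
Conditions: MeNH(OMe)·HCl, EDC·HCl, N-methylmorpholine, CH2Cl2, 0 °C → rt
Reagents that add atoms: N,O-dimethylhydroxylamine hydrochloride, CNOC.Cl
Why: Carbodiimide amide coupling under weakly basic conditions gives the Weinreb amide without moving the beta,gamma double bond into conjugation.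

Step 6
Reactants: 11 N-methoxy-N,4-dimethylpent-3-enamide
Product: 12 6-methyl-1-(trimethylsilyl)hept-5-en-1-yn-3-one
Conditions: TMSC≡CH, n-BuLi, THF, −78 °C; then 11, −78 → −20 °C; cold aq. NH4Cl
Reagents that add atoms: ethynyltrimethylsilane, C#C[Si](C)(C)C
Why: Weinreb ketone synthesis, in which the lithium acetylide adds only once because the chelated tetrahedral adduct persists until the cold buffered quench, which also keeps the beta,gamma-unsaturated ynone from isomerising.

Step 7
Reactants: 12 6-methyl-1-(trimethylsilyl)hept-5-en-1-yn-3-one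
Product: 13 (R)-6-methyl-1-(trimethylsilyl)hept-5-en-1-yn-3-ol
Conditions: Ru[(R,R)-TsDPEN](p-cymene) (1 mol %, 16-electron amido form), i-PrOH, rt
Reagents that add atoms: none
Why: Noyori asymmetric transfer hydrogenation of an ynone, in which hydride and proton pass from the (R,R)-configured ruthenium hydride–amine through a six-membered outer-sphere transition state with the alkynyl group on the arene side, setting the (R)-carbinol, while the base-free medium leaves the alkene, the silyl alkyne and the acidic alpha-methylene alone.

Step 8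
Reactants: 13 (R)-6-methyl-1-(trimethylsilyl)hept-5-en-1-yn-3-ol
Product: 14 (R)-6-methylhept-5-en-1-yn-3-ol
Conditions: K2CO3 (0.2 equiv), MeOH, 0 °C → rt; volatile product kept in solution
Reagents that add atoms: none
Why: Base-catalysed methanolysis of the C(sp)–Si bond (protodesilylation) frees the terminal alkyne and cannot touch the carbinol stereocentre.

Step 9
Reactants: 15 3-hydroxy-3-methylbutanoic acid
Product: 16 3-acetoxy-3-methylbutanoic acid
Conditions: AcCl (excess, neat), 0 °C → rt; then H2O, THF
Reagents that add atoms: acetyl chloride, CC(=O)Cl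
Why: O-acetylation of the tertiary alcohol by the acid chloride, with any mixed anhydride at the carboxyl group hydrolysed again in the aqueous work-up.

Step 10
Reactants: 14 (R)-6-methylhept-5-en-1-yn-3-ol; 16 3-acetoxy-3-methylbutanoic acid
Product: 17 (R)-6-methylhept-5-en-1-yn-3-yl 3-acetoxy-3-methylbutanoate
Conditions: DCC, DMAP (cat.), CH2Cl2, 0 °C → rt
Reagents that add atoms: none
Why: Steglich esterification acylates the secondary propargylic alcohol at oxygen, so the (R) configuration is retained, and catalytic DMAP at low temperature keeps beta-elimination of acetate from the activated acid in check.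

Step 11
Reactants: 9 3,6-bis(methoxymethoxy)benzocyclobutene-1,2-dione
Product: 19 chloro(dimethylglyoxime)(pyridine)[3,6-bis(methoxymethoxy)phthaloyl]cobalt, via bis(triphenylphosphine) phthaloylcobalt chloride 18 (not isolated)
Conditions: ClCo(PPh3)3 (1.05 equiv), PhCl, rt, Ar; then dimethylglyoxime, pyridine, rt; precipitate with Et2O/hexane
Reagents that add atoms: chlorotris(triphenylphosphine)cobalt, Cl[Co-3]([P+](c1ccccc1)(c1ccccc1)c1ccccc1)([P+](c1ccccc1)(c1ccccc1)c1ccccc1)[P+](c1ccccc1)(c1ccccc1)c1ccccc1; dimethylglyoxime, CC(=NO)C(C)=NO; pyridine, c1ccncc1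
Why: Oxidative addition of monovalent cobalt into the strained acyl–acyl bond (strain-release C–C activation) gives the five-membered trivalent cobalt diacyl, and ligand substitution by the chelating dioxime and pyridine gives an air-stable octahedral complex that precipitates free of triphenylphosphine, a nucleophile that could otherwise add to the C3–H quinone in the next step.

Step 12
Reactants: 19 chloro(dimethylglyoxime)(pyridine)[3,6-bis(methoxymethoxy)phthaloyl]cobalt; 17 (R)-6-methylhept-5-en-1-yn-3-yl 3-acetoxy-3-methylbutanoate
Product: 20 (R)-1-[5,8-bis(methoxymethoxy)-1,4-dioxo-1,4-dihydronaphthalen-2-yl]-4-methylpent-3-enyl 3-acetoxy-3-methylbutanoate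
Conditions: 17 (1.5 equiv), CoCl2·6H2O (1 equiv), ClCH2CH2Cl, 25 → 60 °C, Ar
Reagents that add atoms: none
Why: CoCl2·6H2O labilises a ligand on the trivalent cobalt diacyl, the alkyne coordinates and inserts into one acyl–cobalt bond (C1–C2), and C–C reductive elimination from the resulting seven-membered acyl–vinyl cobaltacycle forms C3–C4 and releases monovalent cobalt. The closest known reaction is the naphthoquinone synthesis from phthaloylcobalt complexes and alkynes, which is established for terminal and functionalised alkynes. Ring B closes as a formal [4+2] annulation, by intermolecular migratory insertion followed by ring-closing reductive elimination at the metal. No stereocentre is created, and C1' arrives with the alkyne and keeps its (R) configuration because none of its bonds takes part. The step needs chemoselectivity for the alkyne over the trisubstituted alkene and the two esters, which the acyl–cobalt bond supplies because it inserts alkynes only, and it needs no regiocontrol because both orientations of insertion into the mirror-symmetric diacyl give the same quinone. The neutral dioxime–pyridine ligand set avoids silver salts, which would promote acyloxy migration in a propargylic ester.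

Step 13
Reactants: 20 (R)-1-[5,8-bis(methoxymethoxy)-1,4-dioxo-1,4-dihydronaphthalen-2-yl]-4-methylpent-3-enyl 3-acetoxy-3-methylbutanoate
Product: 21 (R)-1-(5,8-dihydroxy-1,4-dioxo-1,4-dihydronaphthalen-2-yl)-4-methylpent-3-enyl 3-acetoxy-3-methylbutanoate
Conditions: MgBr2·OEt2 (4 equiv), CH2Cl2/Et2O, 0 °C → rt; then cold pH 4 aqueous buffer
Reagents that add atoms: none
Why: Chelation-assisted acetal cleavage, in which magnesium binds each peri ether oxygen together with the neighbouring quinone carbonyl and bromide removes the methoxymethyl group, should spare the C1' ester, the tertiary acetate and the trisubstituted alkene in the aprotic, thiol-free medium before work-up protonates the magnesium naphthazarinate.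

Compound list
1 | 2-bromo-1,4-dimethoxybenzene | COc1ccc(OC)c(Br)c1 | starting material
2 | 1,1-diethoxyethene | C=C(OCC)OCC | starting material
3 | 3,6-dimethoxybenzyne | COC1=CC=C(OC)C#C1 | intermediate
4 | 7,7-diethoxy-2,5-dimethoxybicyclo[4.2.0]octa-1,3,5-triene (diethyl ketal of 5) | CCOC1(OCC)Cc2c(OC)ccc(OC)c21 | intermediate
5 | 3,6-dimethoxybenzocyclobutenone (2,5-dimethoxybicyclo[4.2.0]octa-1,3,5-trien-7-one) | COc1ccc(OC)c2c1CC2=O | intermediate
6 | 2,2-dibromo-3,6-dimethoxybenzocyclobutenone | COc1ccc(OC)c2c1C(Br)(Br)C2=O | intermediate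
7 | 3,6-dimethoxybenzocyclobutene-1,2-dione | COc1ccc(OC)c2c1C(=O)C2=O | intermediate
8 | 3,6-dihydroxybenzocyclobutene-1,2-dione | Oc1ccc(O)c2c1C(=O)C2=O | intermediate
9 | 3,6-bis(methoxymethoxy)benzocyclobutene-1,2-dione | COCOc1ccc(OCOC)c2c1C(=O)C2=O | intermediate
10 | 4-methylpent-3-enoic acid | CC(C)=CCC(=O)O | starting material
11 | N-methoxy-N,4-dimethylpent-3-enamide | CON(C)C(=O)CC=C(C)C | intermediate
12 | 6-methyl-1-(trimethylsilyl)hept-5-en-1-yn-3-one | CC(C)=CCC(=O)C#C[Si](C)(C)C | intermediate
13 | (R)-6-methyl-1-(trimethylsilyl)hept-5-en-1-yn-3-ol | C[Si](C)(C)C#C[C@@H](CC=C(C)C)O | intermediate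
14 | (R)-6-methylhept-5-en-1-yn-3-ol | C#C[C@@H](CC=C(C)C)O | intermediate
15 | 3-hydroxy-3-methylbutanoic acid | CC(C)(O)CC(=O)O | starting material
16 | 3-acetoxy-3-methylbutanoic acid | CC(=O)OC(C)(C)CC(=O)O | intermediate
17 | (R)-6-methylhept-5-en-1-yn-3-yl 3-acetoxy-3-methylbutanoate | C#C[C@@H](CC=C(C)C)OC(=O)CC(C)(C)OC(C)=O | intermediate
18 | chlorobis(triphenylphosphine)[3,6-bis(methoxymethoxy)phthaloyl]cobalt (five-coordinate trivalent cobalt diacyl metallacycle) | COCOc1ccc(OCOC)c2c1C(=O)[Co-2](Cl)([P+](c1ccccc1)(c1ccccc1)c1ccccc1)([P+](c1ccccc1)(c1ccccc1)c1ccccc1)C2=O | intermediate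
19 | chloro(dimethylglyoxime-N,N')(pyridine)[3,6-bis(methoxymethoxy)phthaloyl]cobalt (octahedral trivalent cobalt diacyl metallacycle) | COCOc1ccc(OCOC)c2c1C(=O)[Co-3]3(Cl)([n+]4ccccc4)([N+](O)=C(C)C(C)=[N+]3O)C2=O | intermediate
20 | (R)-1-[5,8-bis(methoxymethoxy)-1,4-dioxo-1,4-dihydronaphthalen-2-yl]-4-methylpent-3-enyl 3-acetoxy-3-methylbutanoate | CC(=O)OC(C)(C)CC(=O)O[C@H](CC=C(C)C)C1=CC(=O)c2c(OCOC)ccc(OCOC)c2C1=O | intermediate
21 | (R)-1-(5,8-dihydroxy-1,4-dioxo-1,4-dihydronaphthalen-2-yl)-4-methylpent-3-enyl 3-acetoxy-3-methylbutanoate | CC(=O)OC(C)(C)CC(=O)O[C@H](CC=C(C)C)C1=CC(=O)c2c(O)ccc(O)c2C1=O | target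

Total step count: 13.
Longest linear sequence: 7 steps (steps 5, 6, 7, 8, 10, 12, 13 from acid 10; the dione arm, steps 1, 2, 3, 4, 11, 12, 13, is equally long).

Steps most likely to fail

Step 12 (annulation). The alkyne may fail to displace a ligand and insert, may oligomerise at cobalt faster than it inserts, or its propargylic C–O bond may ionise under the Lewis acid. The fallback sets out from dione 9 and alkynol 14 and returns at 20. Alkynol 14 is silylated (TBSCl, imidazole, DMF) to the (R)-tert-butyldimethylsilyl ether F1. Its lithium acetylide (n-BuLi, THF, −78 °C) should add once to the symmetric dione 9 to give the 2-alkynyl-2-hydroxybenzocyclobutenone F2, whose new carbinol centre forms as a mixture and is lost in the next operation. Heating in toluene or xylene (110–140 °C) should open the four-membered ring to the ortho-quinoid ketene, which closes onto the alkyne and takes over the hydroxyl hydrogen (Moore rearrangement of an alkynyl hydroxycyclobutenone), giving the C1'-silyloxy quinone F3. HF·pyridine in THF then frees the C1' alcohol F4, and Steglich esterification with acid 16 (DCC, DMAP) gives 20. In this variant ring B is built by thermal electrocyclic ring expansion instead of at a metal.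

Step 3 (demethylation). The Lewis acid may open the strained acyl–acyl bond, or bromide may add to the dione carbonyls, before the second methyl ether is cleaved. The fallback sets out from ketone 5 and returns at 8. The ethers are cleaved one oxidation level earlier, on the more robust monoketone (BBr3, CH2Cl2), giving 3,6-dihydroxybenzocyclobutenone F5. Acetylation (Ac2O, pyridine) gives the diacetate F6, whose ester groups resist hydrogen abstraction and deactivate the ring towards bromination. Radical dibromination as in step 2 gives the geminal dibromide F7, and hot aqueous H2SO4 in AcOH should hydrolyse the dibromide and both aryl acetates in the same operation to give 8.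

Step 13 (acetal removal). Ionisation at C1' with loss of the carboxylate, or acid-induced cyclisation of the prenyl chain, may compete before both acetals are gone. The fallback sets out from diol 8 and returns at 21. Silylation (TBSOTf, 2,6-lutidine, CH2Cl2, −78 °C) gives the bis(tert-butyldimethylsilyl) ether dione F8. ClCo(PPh3)3 inserts to give the bis(triphenylphosphine) phthaloylcobalt chloride F9, which dimethylglyoxime and pyridine convert into the dioxime–pyridine complex F10. Annulation with 17 under the conditions of step 12 gives the bis(silyl ether) quinone F11. Buffered fluoride (HF·pyridine, pyridine, THF, 0 °C) then cleaves the two aryl silyl ethers, which the peri carbonyls make the most labile Si–O bonds present, to give 21 without any Lewis or protic acid strong enough to ionise C1'.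

Further compounds
F1 | step 12 | (R)-tert-butyldimethyl[(6-methylhept-5-en-1-yn-3-yl)oxy]silane | C#C[C@@H](CC=C(C)C)O[Si](C)(C)C(C)(C)C
F2 | step 12 | 2-[(R)-3-(tert-butyldimethylsilyloxy)-6-methylhept-5-en-1-ynyl]-2-hydroxy-3,6-bis(methoxymethoxy)benzocyclobutenone (carbinol carbon of the ring unassigned, mixture) | COCOc1ccc(OCOC)c2c1C(=O)C2(O)C#C[C@@H](CC=C(C)C)O[Si](C)(C)C(C)(C)C
F3 | step 12 | 2-[(R)-1-(tert-butyldimethylsilyloxy)-4-methylpent-3-enyl]-5,8-bis(methoxymethoxy)naphthalene-1,4-dione | CC(C)(C)[Si](C)(C)O[C@H](CC=C(C)C)C1=CC(=O)c2c(OCOC)ccc(OCOC)c2C1=O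
F4 | step 12 | 2-[(R)-1-hydroxy-4-methylpent-3-enyl]-5,8-bis(methoxymethoxy)naphthalene-1,4-dione | O[C@H](CC=C(C)C)C1=CC(=O)c2c(OCOC)ccc(OCOC)c2C1=O
F5 | step 3 | 3,6-dihydroxybenzocyclobutenone | Oc1ccc(O)c2c1CC2=O
F6 | step 3 | 3,6-diacetoxybenzocyclobutenone | CC(=O)Oc1ccc(OC(C)=O)c2c1CC2=O
F7 | step 3 | 3,6-diacetoxy-2,2-dibromobenzocyclobutenone | CC(=O)Oc1ccc(OC(C)=O)c2c1C(Br)(Br)C2=O
F8 | step 13 | 3,6-bis(tert-butyldimethylsilyloxy)benzocyclobutene-1,2-dione | CC(C)(C)[Si](C)(C)Oc1ccc(O[Si](C)(C)C(C)(C)C)c2c1C(=O)C2=O
F9 | step 13 | chlorobis(triphenylphosphine)[3,6-bis(tert-butyldimethylsilyloxy)phthaloyl]cobalt | CC(C)(C)[Si](C)(C)Oc1ccc(O[Si](C)(C)C(C)(C)C)c2c1C(=O)[Co-2](Cl)([P+](c1ccccc1)(c1ccccc1)c1ccccc1)([P+](c1ccccc1)(c1ccccc1)c1ccccc1)C2=O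
F10 | step 13 | chloro(dimethylglyoxime-N,N')(pyridine)[3,6-bis(tert-butyldimethylsilyloxy)phthaloyl]cobalt | CC(C)(C)[Si](C)(C)Oc1ccc(O[Si](C)(C)C(C)(C)C)c2c1C(=O)[Co-3]3(Cl)([n+]4ccccc4)([N+](O)=C(C)C(C)=[N+]3O)C2=O
F11 | step 13 | (R)-1-[5,8-bis(tert-butyldimethylsilyloxy)-1,4-dioxo-1,4-dihydronaphthalen-2-yl]-4-methylpent-3-enyl 3-acetoxy-3-methylbutanoate | CC(=O)OC(C)(C)CC(=O)O[C@H](CC=C(C)C)C1=CC(=O)c2c(O[Si](C)(C)C(C)(C)C)ccc(O[Si](C)(C)C(C)(C)C)c2C1=O
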